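**Retrosyn­thetic overview**

1. Target 25 ← SN2 demethylation of diester 24 ← Lombardo–Takai methylenation (adds C17) of the 16-ketone 23 ← β-face dihydroxylation of the C2=C3 alkene of 22.
2. Key disconnection C12–C13 (ring C): Prins closure of the ring E acyloxycarbenium ion (from lactol acetate 18) onto ring D held as a spiro-cyclopent-3-ene. Enabling feature: C12 is the acylal carbon that carries the lactone oxygen (1,5 to C20), and C13/C16 are the two ends of a C=C in a ring D whose two arms on C8 (C14H2–C13H= and C15H2–C16H=) are identical, so C8 is prochiral in the precursor and C16 receives the oxygen that later becomes the methylene.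
3. 18 ← aldehyde next to the C20 ester (assisted hydrolysis) ← triene 14 (Mg/MeOH sets C5/C6) ← bis(enol triflate) of diketone 12; C4 by methylation; ring A by annulation of the ring B β-keto ester 8 with methyl 3-oxopent-4-enoate.
4. Ring B and the spiro carbon ← intramolecular Michael addition onto the cyclopentenone of 7; C9 ← amine-catalysed Michael addition of dimethyl 3-oxopentanedioate to dienal 4 (from a Suzuki coupling).
5. Ring order: D (bought) → B → A → E → C (key step); C17 is added last.

Key step: step 12

Remark: gibberellin numbering is used throughout (ring A C1–C5/C10, ring B C5/C6/C8/C9/C10, ring C C8/C9/C11–C14, ring D C8/C13–C16, lactone ring E C9/C10/C20/O/C12/C11); methyl 3-oxopent-4-enoate 9 is assumed to be purchasable and is used freshly distilled.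

Step 1
Reactants: 1 3-bromocyclopent-2-en-1-one; 2 (E)-2-(3,3-diethoxyprop-1-en-1-yl)-4,4,5,5-tetramethyl-1,3,2-dioxaborolane
Product: 4 (E)-3-(3-oxocyclopent-1-en-1-yl)prop-2-enal, via diethyl acetal 3 (not isolated)
Conditions: PdCl2(dppf) (3 mol %), K2CO3, dioxane/H2O, 80 °C; then 1 M HCl, THF, rt
Reagents that add atoms: water, O
Why: Suzuki–Miyaura coupling of the β-bromo enone (a vinylogous acyl bromide that undergoes oxidative addition readily) with the (E)-alkenyl boronate proceeds with retention of alkene geometry, and the diethyl acetal is cleaved to the enal by dilute acid in the work-up.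

Step 2
Reactants: 4 (E)-3-(3-oxocyclopent-1-en-1-yl)prop-2-enal; 5 dimethyl 3-oxopentanedioate
Product: 7 dimethyl 2-[(1S)-3,3-dimethoxy-1-(3-oxocyclopent-1-en-1-yl)propyl]-3-oxopentanedioate, via aldehyde adduct 6 (not isolated)
Conditions: (R)-2-{bis[3,5-bis(trifluoromethyl)phenyl][(trimethylsilyl)oxy]methyl}pyrrolidine (10 mol %), PhCO2H (10 mol %), CH2Cl2, −10 °C; then HC(OMe)3, MeOH, p-TsOH (cat.), 0 °C
Reagents that add atoms: trimethyl orthoformate, COC(OC)OC
Why: Secondary-amine (iminium-ion) catalysed Michael addition in which the iminium ion of the enal directs the β-keto ester carbon C10 to C9 (β to the aldehyde), the diaryl(silyloxy)methyl group of the (R)-catalyst shields one face of the s-trans iminium ion so that C9 should form in the (S) configuration drawn, and acetalisation in the same flask protects the aldehyde against aldol condensation with the second active methylene group.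

Step 3
Reactants: 7 dimethyl 2-[(1S)-3,3-dimethoxy-1-(3-oxocyclopent-1-en-1-yl)propyl]-3-oxopentanedioate
Product: 8 spiro diketone (dimethyl 4-(2,2-dimethoxyethyl)-2,7-dioxospiro[4.4]nonane-1,3-dicarboxylate; both C8 epimers)
Conditions: DBU (0.3 equiv), MeCN, 0 °C to rt
Reagents that add atoms: none
Why: Base-mediated intramolecular Michael addition (5-exo-trig) of the remaining β-keto ester carbon C6 to the β,β-disubstituted cyclopentenone closes ring B and creates the quaternary spiro carbon C8, whose configuration is deliberately left uncontrolled because both epimers converge on 14, where ring D is a symmetrical cyclopent-3-ene, while C6 and C10 stay enolisable.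

Step 4
Reactants: 8 spiro diketone; 9 methyl 3-oxopent-4-enoate
Product: 11 tricyclic dienol triester (C3 enol; C4–CO2Me; C5=C6–CO2Me; C10 quaternary), via Michael adduct 10 (not isolated)
Conditions: 9 (1.3 equiv), Cs2CO3 (0.5 equiv), MeCN, 0 °C to rt; then piperidine, AcOH (cat.), PhMe, 60 °C
Reagents that add atoms: none
Why: Robinson-type annulation in which Michael addition occurs at C10 (the less hindered β-keto ester carbon, C6 being neopentylic to the spiro centre) on the face anti to the C9 side chain, which sets the quaternary C10 with its C20 ester cis to C11, and Knoevenagel-type aldol condensation of the doubly activated C4 methylene onto the C5 ketone then closes ring A to give the conjugated, hydrogen-bonded dienol.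

Step 5
Reactants: 11 tricyclic dienol triester
Product: 12 C4-methylated diketone (C3 ketone; 4β-methyl; 4α-CO2Me; C5=C6 enoate; ring D ketone; both C8 epimers)
Conditions: MeI, K2CO3, acetone, rt
Reagents that add atoms: iodomethane, CI
Why: C-Alkylation of the vinylogous β-keto ester anion at its central carbon C4 (as in alkylations of 4-oxocyclohex-2-enecarboxylates) moves the alkene to C5=C6 in conjugation with the C7 ester, and iodomethane approaches anti to the C20 ester that stands pseudo-axial on C10 (1,3 to C4), so that C18 should be β and the C19 ester α.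

Step 6
Reactants: 12 C4-methylated diketone
Product: 13 bis(enol triflate) (C2=C3–OTf in ring A; C13=C16–OTf in ring D; both C8 epimers)
Conditions: KN(SiMe3)2 (2.3 equiv), THF, −78 °C; then PhNTf2 (2.4 equiv), −78 to 0 °C
Reagents that add atoms: N-phenylbis(trifluoromethanesulfonimide), O=S(=O)(N(c1ccccc1)S(=O)(=O)C(F)(F)F)C(F)(F)F
Why: Kinetic enolate formation with a hindered amide base followed by O-sulfonylation (enol triflate synthesis) works on both ketones because the ring A ketone can enolise only towards C2 and the ring D ketone is deprotonated at the α-methylene remote from the quaternary spiro carbon, so each C8 epimer gives a triflate whose ring D double bond lies between C13 and C16.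

Step 7
Reactants: 13 bis(enol triflate)
Product: 14 triene (C2=C3; C5=C6 enoate; ring D as spiro-cyclopent-3-ene)
Conditions: Pd(OAc)2 (5 mol %), PPh3, HCO2H, n-Bu3N, DMF, 60 °C
Reagents that add atoms: none
Why: Palladium-catalysed formate reduction of alkenyl triflates (hydride transfer to the alkenylpalladium intermediate) replaces both triflate groups by hydrogen without moving the double bonds, and because ring D now has two identical arms on C8 the two spiro epimers become one compound.

Step 8
Reactants: 14 triene
Product: 15 trans-fused triester acetal (5β-H; 6β-CO2Me; C2=C3; spiro-cyclopent-3-ene)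
Conditions: Mg turnings, MeOH, 0 °C to rt; then NaOMe (cat.), MeOH, rt
Reagents that add atoms: none
Why: Dissolving-metal conjugate reduction (Mg in methanol) touches only the electron-poor C5=C6 enoate, the C5 carbanion is expected to be protonated from the β-face, anti to the C19 and C20 ester groups that both project over the α-face, which gives the trans A/B junction, and the C6 ester is then equilibrated by methoxide to the more stable β-ester trans to C4.

Step 9
Reactants: 15 trans-fused triester acetal
Product: 16 aldehyde (C12 as CHO)
Conditions: 1 M HCl, THF, rt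
Reagents that add atoms: water, O
Why: Acid-catalysed acetal hydrolysis liberates the C12 aldehyde while the isolated alkenes and the hindered methyl esters are inert to dilute aqueous acid.

Step 10
Reactants: 16 aldehyde
Product: 17 δ-lactol (pseudo-acid; ring E closed between C20 and C12; both anomers)
Conditions: LiOH (1.2 equiv), THF/H2O, 0 °C; then 1 M HCl to pH 3
Reagents that add atoms: lithium hydroxide, [Li+].[OH-]
Why: Neighbouring-group-assisted ester hydrolysis in which hydroxide adds to the aldehyde and the hydrate alkoxide attacks the otherwise very hindered C20 ester through a six-membered transition state and expels methoxide, so that only this ester is cleaved, the unassisted C7 and C19 esters survive, and acidification returns the ring-closed lactol.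

Step 11
Reactants: 17 δ-lactol
Product: 18 lactol acetate (cyclic acylal; both anomers)
Conditions: Ac2O, pyridine, DMAP (cat.), CH2Cl2, 0 °C
Reagents that add atoms: acetic anhydride, CC(=O)OC(C)=O
Why: DMAP-catalysed O-acetylation of the lactol hydroxyl traps the ring form as the cyclic acylal, and the anomeric configuration at C12 does not matter because C12 becomes planar in the next step.

Step 12
Reactants: 18 lactol acetate
Product: 20 pentacyclic 16-acetate (rings A to E complete; C2=C3; 16-OAc anti to C12), via acyloxycarbenium ion 19 (not isolated)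
Conditions: BF3·OEt2 (3 equiv), AcOH (10 equiv), CH2Cl2, −40 to 0 °C
Reagents that add atoms: acetic acid, CC(O)=O
Why: Proposed new method: BF3·OEt2 ionises the exocyclic acetate of the cyclic acylal to the ring E acyloxycarbenium ion 19, its carbon C12 is attacked by the ring D alkene, and the C16 cation is captured by acetate on the opposite face (a Prins cyclisation of an acyl-stabilised carbenium ion); the closest known reactions are the BF3·OEt2/AcOH Prins cyclisation of α-acetoxy ethers and the N-acyliminium–alkene cyclisation in carboxylic acids, the cation here being less stabilised and therefore more electrophilic. Ring C closes in a 6-exo-trig mode (the C12=O+ bond and the C13=C16 bond both stay outside the new six-membered ring), which completes the bicyclo[3.2.1]octane of rings C and D inside the bicyclo[3.3.1] lactone. C12 is controlled by the preformed lactone, because its oxygen is already tied to C20 and must become axial on ring C, cis to C10, whatever the anomeric configuration of 18. C8 and C13 are set by group selection, since ring E holds C12 on the α-face of ring B and only the alkene carbon of the arm cis to C11 can be reached, on the alkene face turned towards C9, so that the prochiral spiro carbon is desymmetrised; C16 results from anti addition and is erased in step 14. The step needs exocyclic ionisation of the acylal and capture of the C16 cation faster than proton loss or 1,2-shift, which the excess of AcOH and the low temperature are meant to secure, and it needs the ring A alkene to stay out, which follows from its remoteness and from the fact that its attack would place a cation on C3 next to the ester-bearing C4.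

Step 13
Reactants: 20 pentacyclic 16-acetate
Product: 21 16-alcohol
Conditions: K2CO3 (cat.), MeOH, 0 °C
Reagents that add atoms: none
Why: Base-catalysed transesterification (Zemplén-type methanolysis) removes the unhindered secondary acetate, whereas the bridged lactone is held closed by its 1,3-diaxial geometry and the neopentylic methyl esters do not exchange.

Step 14
Reactants: 21 16-alcohol
Product: 22 16-ketone (C2=C3 retained)
Conditions: Dess–Martin periodinane, NaHCO3, CH2Cl2, rt
Reagents that add atoms: none
Why: Dess–Martin oxidation of the only free hydroxyl gives the ring D ketone under buffered, non-epimerising conditions and removes the C16 stereocentre.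

Step 15
Reactants: 22 16-ketone
Product: 23 2β,3β-diol 16-ketone
Conditions: OsO4 (2 mol %), NMO, acetone/H2O, rt
Reagents that add atoms: N-methylmorpholine N-oxide, C[N+]1([O-])CCOCC1; water, O
Why: Catalytic OsO4 syn-dihydroxylation of the only alkene should occur on the β-face of ring A because the α-face is covered by the axial C19 ester on C4 and by the lactone carbonyl C20 on C10, which sets the 2β,3β-diol.

Step 16
Reactants: 23 2β,3β-diol 16-ketone
Product: 24 dimethyl ester of the target (C16=C17 methylene in place)
Conditions: Zn, CH2Br2, TiCl4, THF/CH2Cl2, 0 °C to rt (excess reagent)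
Reagents that add atoms: dibromomethane, BrCBr
Why: Lombardo–Takai methylenation converts the ketone into the exocyclic methylene with a non-basic gem-dimetallic reagent, which avoids base-induced retro-aldol epimerisation of the 3-hydroxyl β to the C19 ester and leaves the lactone and esters untouched.

Step 17
Reactants: 24 dimethyl ester of the target
Product: 25 target CNP0212122.1
Conditions: n-PrSLi, HMPA, rt; then 1 M HCl to pH 3
Reagents that add atoms: none
Why: SN2 dealkylation of both methyl esters by the soft thiolate at the methyl carbon avoids attack at the hindered acyl carbons (C19 is neopentylic and axial) and does not deprotonate the diol, and acidification gives the diacid with the δ-lactone intact.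

**Compound list**

1 | 3-bromocyclopent-2-en-1-one | O=C1C=C(Br)CC1 | starting material
2 | (E)-2-(3,3-diethoxyprop-1-en-1-yl)-4,4,5,5-tetramethyl-1,3,2-dioxaborolane | CCOC(OCC)/C=C/B1OC(C)(C)C(C)(C)O1 | starting material
3 | 3-[(E)-3,3-diethoxyprop-1-en-1-yl]cyclopent-2-en-1-one | CCOC(OCC)/C=C/C1=CC(=O)CC1 | intermediate (not isolated)
4 | (E)-3-(3-oxocyclopent-1-en-1-yl)prop-2-enal | O=C/C=C/C1=CC(=O)CC1 | intermediate
5 | dimethyl 3-oxopentanedioate | COC(=O)CC(=O)CC(=O)OC | starting material
6 | dimethyl 2-[(1S)-3-oxo-1-(3-oxocyclopent-1-en-1-yl)propyl]-3-oxopentanedioate (C10 epimers) | COC(=O)CC(=O)C(C(=O)OC)[C@H](CC=O)C1=CC(=O)CC1 | intermediate (not isolated)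
7 | dimethyl 2-[(1S)-3,3-dimethoxy-1-(3-oxocyclopent-1-en-1-yl)propyl]-3-oxopentanedioate (C10 epimers) | COC(=O)CC(=O)C(C(=O)OC)[C@H](CC(OC)OC)C1=CC(=O)CC1 | intermediate
8 | dimethyl 4-(2,2-dimethoxyethyl)-2,7-dioxospiro[4.4]nonane-1,3-dicarboxylate: ring B β-keto diester spiro-fused at C8 to the ring D ketone; C9 as in 7; both C8 epimers; C6 and C10 enolisable | O=C1C(C(=O)OC)[C@H](CC(OC)OC)C2(CC(=O)CC2)C1C(=O)OC | intermediate
9 | methyl 3-oxopent-4-enoate | C=CC(=O)CC(=O)OC | starting material
10 | Michael adduct: 8 with the 5-methoxy-3,5-dioxopentyl chain (C1 to C4 and C19) on C10, anti to the C9 side chain | O=C1[C@](CCC(=O)CC(=O)OC)(C(=O)OC)[C@H](CC(OC)OC)C2(CC(=O)CC2)C1C(=O)OC | intermediate (not isolated)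
11 | tricyclic dienol triester: ring A annulated (C3 enol, C4–CO2Me, C5=C6–CO2Me), C10 quaternary with C20 ester, C9 bearing CH2CH(OMe)2, spiro ring D ketone (both C8 epimers) | OC1=C(C(=O)OC)C2=C(C(=O)OC)C3(CC(=O)CC3)[C@@H](CC(OC)OC)[C@]2(C(=O)OC)CC1 | intermediate
12 | C4-methylated diketone: C3 ketone, 4β-methyl (C18), 4α-CO2Me (C19), C5=C6 enoate, ring D ketone (both C8 epimers) | O=C1[C@@](C)(C(=O)OC)C2=C(C(=O)OC)C3(CC(=O)CC3)[C@@H](CC(OC)OC)[C@]2(C(=O)OC)CC1 | intermediate
13 | bis(enol triflate): C2=C3–OTf in ring A and C13=C16–OTf in ring D (both C8 epimers) | COC(=O)[C@]1(C)C(OS(=O)(=O)C(F)(F)F)=CC[C@@]2(C(=O)OC)[C@H](CC(OC)OC)C3(CC(OS(=O)(=O)C(F)(F)F)=CC3)C(C(=O)OC)=C12 | intermediate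
14 | triene: C2=C3, C5=C6 enoate, ring D as spiro-cyclopent-3-ene (C8 no longer stereogenic) | COC(=O)[C@]1(C)C=CC[C@@]2(C(=O)OC)[C@H](CC(OC)OC)C3(CC=CC3)C(C(=O)OC)=C12 | intermediate
15 | trans-fused triester acetal: 5β-H, 6β-CO2Me, C2=C3, spiro-cyclopent-3-ene, C12 dimethyl acetal | COC(=O)[C@]1(C)C=CC[C@@]2(C(=O)OC)[C@H](CC(OC)OC)C3(CC=CC3)[C@@H](C(=O)OC)[C@H]12 | intermediate
16 | aldehyde: as 15 with C12 as CHO | COC(=O)[C@]1(C)C=CC[C@@]2(C(=O)OC)[C@H](CC=O)C3(CC=CC3)[C@@H](C(=O)OC)[C@H]12 | intermediate
17 | δ-lactol (pseudo-acid): ring E closed from the C20 carbonyl to C12, 12-OH (both anomers) | COC(=O)[C@]1(C)C=CC[C@@]2(C(=O)O4)[C@H](CC4O)C3(CC=CC3)[C@@H](C(=O)OC)[C@H]12 | intermediate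
18 | lactol acetate: cyclic acylal at C12 (both anomers) | COC(=O)[C@]1(C)C=CC[C@@]2(C(=O)O4)[C@H](CC4OC(C)=O)C3(CC=CC3)[C@@H](C(=O)OC)[C@H]12 | intermediate
19 | ring E acyloxycarbenium ion (C12=O+) | COC(=O)[C@]1(C)C=CC[C@@]2(C(=O)[O+]=4)[C@H](CC4)C3(CC=CC3)[C@@H](C(=O)OC)[C@H]12 | intermediate (not isolated)
20 | pentacyclic 16-acetate: rings A to E complete, C2=C3, C7 and C19 methyl esters, 16-OAc anti to the C12–C13 bond | CC(=O)O[C@@H]1C[C@]23C[C@H]1[C@@H]1C[C@H]2[C@@]2(CC=C[C@@](C)(C(=O)OC)[C@H]2[C@@H]3C(=O)OC)C(=O)O1 | intermediate
21 | 16-alcohol of 20 | O[C@@H]1C[C@]23C[C@H]1[C@@H]1C[C@H]2[C@@]2(CC=C[C@@](C)(C(=O)OC)[C@H]2[C@@H]3C(=O)OC)C(=O)O1 | intermediate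
22 | 16-ketone (17-nor ketone) with C2=C3 | O=C1C[C@]23C[C@H]1[C@@H]1C[C@H]2[C@@]2(CC=C[C@@](C)(C(=O)OC)[C@H]2[C@@H]3C(=O)OC)C(=O)O1 | intermediate
23 | 2β,3β-diol 16-ketone | O=C1C[C@]23C[C@H]1[C@@H]1C[C@H]2[C@@]2(C[C@H](O)[C@H](O)[C@@](C)(C(=O)OC)[C@H]2[C@@H]3C(=O)OC)C(=O)O1 | intermediate
24 | 7,19-dimethyl ester of the target | C=C1C[C@]23C[C@H]1[C@@H]1C[C@H]2[C@@]2(C[C@H](O)[C@H](O)[C@@](C)(C(=O)OC)[C@H]2[C@@H]3C(=O)OC)C(=O)O1 | intermediate
25 | CNP0212122.1: 2β,3β-dihydroxy-16-ene 7,19-dioic acid 20,12-lactone | C=C1C[C@]23C[C@H]1[C@@H]1C[C@H]2[C@@]2(C[C@H](O)[C@H](O)[C@@](C)(C(=O)O)[C@H]2[C@@H]3C(=O)O)C(=O)O1 | target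

Total step count: 17. Longest linear sequence: 17 steps (1 to 25); 2, 5 and 9 are bought.

**Steps most likely to fail**

Step 12 (Proposed new method). What may go wrong: the acylal may ionise in the ring-opening sense (loss of the lactone carboxylate instead of the acetate); the C16 cation may lose a proton or undergo a 1,2-shift before acetate capture; or the C7 ester carbonyl may take part at C16. The fallback uses known chemistry, an intramolecular aldol addition with lactonisation. It sets out from diketone 12, from which the C8 epimer that has the ring D ketone on the arm trans to the C9 side chain is separated by chromatography. HC(OMe)3/MeOH/PPTS ketalises only the unhindered ring D ketone to give the dimethyl ketal F1; KN(SiMe3)2/PhNTf2 gives the C3 enol triflate F2; Pd(OAc)2/PPh3/HCO2H/n-Bu3N gives the C2=C3 alkene F3; Mg/MeOH followed by NaOMe gives the trans-fused ester F4; and 1 M HCl/THF unmasks ketone and aldehyde together to give the keto aldehyde F5. K2CO3 in MeOH then brings about aldol addition of the C13 enolate to the aldehyde (the C15 enolate cannot reach C12); the reversibly formed 12-alkoxide that is axial closes the lactone on the C20 ester, and this gives ketone 22, where the route is rejoined.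

Step 8. What may go wrong: poor facial selectivity in the protonation at C5 (cis ring fusion), or incomplete reduction of the tetrasubstituted enoate. The fallback sets C5 by hydride delivery before C4 is quaternary. It sets out from dienol 11, whose keto tautomer (an alkylidene β-keto ester) is reduced at C5 by the Hantzsch ester (diethyl 2,6-dimethyl-1,4-dihydropyridine-3,5-dicarboxylate, PhMe, 60 °C), with hydride arriving anti to the C20 ester, to give the saturated β-keto ester F6. K2CO3/MeI methylates C4 anti to C20 on the now rigid trans-fused chair to give the C4-methylated saturated diketone F7; KN(SiMe3)2/PhNTf2 gives the bis(enol triflate) F8; and Pd(OAc)2/PPh3/HCO2H/n-Bu3N reduction gives 15, where the route is rejoined.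

Step 10. What may go wrong: loss of chemoselectivity, namely base-induced aldol self-condensation of the aldehyde or unassisted hydrolysis of the C7 ester competing with the assisted cleavage at C20. The fallback avoids the free acid altogether. It sets out from aldehyde 16, which Ac2O with Sc(OTf)3 (cat.) converts into the geminal diacetate F9. Under the conditions of step 12 the acetoxycarbenium ion from F9 is trapped by the carbonyl oxygen of the neighbouring C20 methyl ester (six-membered dioxanylium ion), acetate removes the O-methyl group as methyl acetate, and the lactol acetate 18 formed in the flask cyclises on to 20, where the route is rejoined.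

**Further compounds**

F1 | step 12 | C16 dimethyl ketal of 12 (C8 epimer with the ring D carbonyl on the arm trans to C11) | O=C1[C@@](C)(C(=O)OC)C2=C(C(=O)OC)[C@]3(CC(OC)(OC)CC3)[C@@H](CC(OC)OC)[C@]2(C(=O)OC)CC1
F2 | step 12 | C3 enol triflate of F1 | COC(=O)[C@]1(C)C(OS(=O)(=O)C(F)(F)F)=CC[C@@]2(C(=O)OC)[C@H](CC(OC)OC)[C@@]3(CC(OC)(OC)CC3)C(C(=O)OC)=C12
F3 | step 12 | C2=C3 alkene from F2 (C5=C6 enoate, C16 ketal) | COC(=O)[C@]1(C)C=CC[C@@]2(C(=O)OC)[C@H](CC(OC)OC)[C@@]3(CC(OC)(OC)CC3)C(C(=O)OC)=C12
F4 | step 12 | trans-fused ester from F3 (5β-H, 6β-CO2Me, C16 ketal, C12 acetal) | COC(=O)[C@]1(C)C=CC[C@@]2(C(=O)OC)[C@H](CC(OC)OC)[C@@]3(CC(OC)(OC)CC3)[C@@H](C(=O)OC)[C@H]12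
F5 | step 12 | keto aldehyde (C16 ketone, C12 aldehyde) | COC(=O)[C@]1(C)C=CC[C@@]2(C(=O)OC)[C@H](CC=O)[C@@]3(CC(=O)CC3)[C@@H](C(=O)OC)[C@H]12
F6 | step 8 | saturated β-keto ester from 11 (5β-H, 6β-CO2Me; C4 enolisable; both C8 epimers) | O=C1C(C(=O)OC)[C@H]2[C@H](C(=O)OC)C3(CC(=O)CC3)[C@@H](CC(OC)OC)[C@]2(C(=O)OC)CC1
F7 | step 8 | C4-methylated saturated diketone (4β-methyl, 4α-CO2Me; both C8 epimers) | O=C1[C@@](C)(C(=O)OC)[C@H]2[C@H](C(=O)OC)C3(CC(=O)CC3)[C@@H](CC(OC)OC)[C@]2(C(=O)OC)CC1
F8 | step 8 | bis(enol triflate) of F7 (both C8 epimers) | COC(=O)[C@]1(C)C(OS(=O)(=O)C(F)(F)F)=CC[C@@]2(C(=O)OC)[C@H](CC(OC)OC)C3(CC(OS(=O)(=O)C(F)(F)F)=CC3)[C@@H](C(=O)OC)[C@H]12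
F9 | step 10 | geminal diacetate (acylal) of aldehyde 16 | COC(=O)[C@]1(C)C=CC[C@@]2(C(=O)OC)[C@H](CC(OC(C)=O)OC(C)=O)C3(CC=CC3)[C@@H](C(=O)OC)[C@H]12
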